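# Proposed synthesis of (3S)-5,7-dihydroxy-3-(5-hydroxy-2,2-dimethyl-2H-chromen-8-yl)chroman-4-one (12)

## The problem

The target is a (3S)-isoflavanone: a 5,7-dihydroxychroman-4-one (rings A and C) that carries at C3 a 5-hydroxy-2,2-dimethyl-2H-chromen-8-yl group (benzene ring B fused to pyran ring D). Its only stereocentre, C3, is tertiary, benzylic and α to the C4 ketone. It is lost by enolization under base and more slowly under acid, so it must be made late, under neutral conditions, by catalyst control, since no other stereocentre exists to direct it. In any route through the flat isoflavone, the hydrogen that adds to C2 creates no stereocentre, and C3 is fixed only by hydrogen transfer to an enol-type carbon. Ring B is a 1,2,3,4-tetrasubstituted benzene: the pyran oxygen is ortho to C1' and the pyran carbon lies between the two oxygens, so ring D must be closed on the more hindered of two resorcinol oxygens. The pyran double bond of ring D is an electron-rich styrene that will not survive boron halides, hydrogenolysis or electrophilic oxidants, so the three phenols need groups that leave under near-neutral conditions.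

The feature that opens a shorter way is this: C2 is a methylene bonded only to O1 of ring A and to C3, so it has the connectivity of the methyl carbon of an aryl methyl ether. C3 carries one aryl group (ring B) and one acyl group (C4), the pattern of a donor/acceptor carbene. The C2–C3 bond can therefore be formed by insertion of a C3 carbene into a C–H bond of a ring A methoxy group, which closes ring C and creates C3 in one neutral step.

## Retrosynthesis

**12 ⇒ 11.** Only three O–Si bonds are cut. Silyl ethers are preferred to methyl, benzyl or acetal groups because they leave with buffered fluoride, which touches neither C3 nor ring D, and because they have no C–H bond α to oxygen. The forward step must stay near neutral.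

**11 ⇒ 10.** The C2–C3 bond and the C3–H bond are cut together, which leads back to the α-diazo ketone 10, whose ring A methoxy group is the future O1–C2 unit. The neighbouring cuts are weaker: C3–C1' leaves ring C still to be made and demands an enantioselective arylation at an enolizable carbon, while O1–C2 (oxa-Michael closure) and C3–H (isoflavone reduction) leave the stereocentre to a protonation. Here C3 becomes stereogenic in an irreversible, non-basic C–C bond formation. The precursor 10 is acyclic between the two arenes and achiral. The forward reaction must prefer C–H insertion to attack on the flanking oxygens and must distinguish the two faces of the carbene.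

**10 ⇒ 9.** The C=N2 unit is cut, leading to deoxybenzoin 9 by diazo transfer to a methylene activated by both the carbonyl group and ring B. The reaction must spare three aryl silyl ethers.

**9 ⇒ 8 + 6.** The bond between the α-carbon and C8 of the chromene (the future C3–C1' bond) is cut while that carbon is still a CH2 group, so the union of the two halves raises no stereochemical question. Palladium-catalysed α-arylation of methyl ketone 8 with bromide 6 is preferred to Friedel–Crafts acylation of ring A, whose acid would destroy ring D. The two fragments are of similar size and each is three steps or fewer from a purchasable phenol.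

**6 ⇒ 3 ⇒ 2 ⇒ 1.** The O–C and C–C bonds of ring D are cut by a propargyl Claisen sequence from ether 3. The bromine of 4-bromoresorcinol 1 does double duty: it blocks one ortho position, so the rearrangement can only go to the carbon between the two oxygens, and it is the handle for the arylation. This settles the 1,2,3,4-pattern of ring B without any isomer separation after ring closure.

**8 ⇒ 7.** Two O–Si bonds are cut. Acetophenone 7 already holds the acetyl group, the methoxy group that becomes O1–C2, and the two oxygens of C5 and C7.

## Roads not taken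

**Alternative 1:** The most obvious cut is C3–C1' on the flat chromone, followed by addition of hydrogen across C2=C3. Iodochromone A1 and boronate A2 (from 6) would be joined by Suzuki coupling to isoflavone A3, and the key step would be an asymmetric (transfer) hydrogenation of A3. The chosen plan is better for these reasons:
- In A3 the hydride enters at C2, which does not become a stereocentre, so C3 is set only when an enol-type carbon takes up hydrogen.
- The catalysts that control this best act by dynamic kinetic resolution and do not stop at the ketone oxidation level, which costs a further redox step.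
- A hydrogenation catalyst must also tell C2=C3 from the pyran double bond of ring D.
- Ring C must be built and iodinated separately (about three steps for A1, one for A2), whereas in the chosen plan ring C costs no step because C2 is already present in 7.

**Alternative 2:** The cut is again C3–C1', but at a quaternary C3. β-Keto allyl ester A4 would be arylated with aryllead triacetate A5 to give A6, and the key step would be a palladium-catalysed decarboxylative protonation of A6 with a chiral ligand. The chosen plan is better for these reasons: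
- A5 must be made from 6 through a boron or tin compound and Pb(OAc)4, an oxidant that also attacks the electron-rich pyran double bond, and it brings stoichiometric lead.
- C3 is once more set by proton transfer to an enolate, here beside a bulky C5 substituent.
- A4 requires ring C to be made and acylated first, so the sequence is about three steps longer.

**Alternative 3:** The cut follows the biosynthesis: the C3–C1' bond is made by 1,2-shift of ring B from the carbon that becomes C2. Chalcone A7 would be rearranged oxidatively with Tl(NO3)3 or a hypervalent iodine reagent in methanol and cyclized to A3. The chosen plan is better for these reasons: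
- The oxidant needed for the aryl shift meets in ring D an alkene more electron-rich than the enone it is meant for.
- The cation left at C2 after the shift is flanked by the C3–H bond, which is lost at once to give the chromone, so the migration cannot pass on stereochemical information.
- The sequence therefore ends at A3 and inherits every problem of Alternative 1.

Key step: step 7

Assumption: the sense of induction of the chiral dirhodium catalyst in step 7 cannot be derived from a close analogue, so the route is written for the enantiomer of Rh2(PTAD)4 that delivers (3S). Compounds 1 and 7, 3-chloro-3-methylbut-1-yne and 5,7-dihydroxychroman-4-one are taken as purchasable.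

## Route

Step 1
Reactants: 1 4-bromobenzene-1,3-diol (4-bromoresorcinol)
Product: 2 2-bromo-5-[(triisopropylsilyl)oxy]phenol
Conditions: TIPSCl (1.05 equiv), imidazole, CH2Cl2, −20 → 0 °C
Reagents that add atoms: chlorotriisopropylsilane, CC(C)[Si](Cl)(C(C)C)C(C)C
Why: Selective silylation of the less hindered phenol: the hydroxyl para to bromine is open, while the other is flanked by the halogen, so the bulky chlorosilane should react at the former, in line with the preference of this diol for O-functionalization remote from bromine. The bromine stays as blocking group and later coupling handle.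

Step 2
Reactants: 2 2-bromo-5-[(triisopropylsilyl)oxy]phenol
Product: 3 1-bromo-2-[(2-methylbut-3-yn-2-yl)oxy]-4-[(triisopropylsilyl)oxy]benzene
Conditions: 3-chloro-3-methylbut-1-yne (1.5 equiv), DBU, CuCl2 (1 mol %), MeCN, 0 °C
Reagents that add atoms: 3-chloro-3-methylbut-1-yne, CC(C)(Cl)C#C
Why: Copper-catalysed propargylic etherification (substitution through a copper allenylidene), the standard entry to aryl 1,1-dimethylpropargyl ethers and effective for hindered phenols; the aryl silyl ether should tolerate DBU at 0 °C.

Step 3
Reactants: 3 1-bromo-2-[(2-methylbut-3-yn-2-yl)oxy]-4-[(triisopropylsilyl)oxy]benzene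
Product: 6 8-bromo-2,2-dimethyl-5-[(triisopropylsilyl)oxy]-2H-chromene, via allenylphenol 4 (not isolated), via ortho-quinone methide 5 (not isolated)
Conditions: N,N-diethylaniline, 180 °C
Reagents that add atoms: none
Why: Aromatic propargyl Claisen rearrangement to 4, then 1,5-hydrogen shift to 5 and oxa-6π electrocyclization. The [3,3] shift can only go to the free ortho carbon between the two oxygens because the other ortho position carries bromine, so ring D closes on the oxygen next to the future C1' as in the target.

Step 4
Reactants: 7 1-(2,4-dihydroxy-6-methoxyphenyl)ethan-1-one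
Product: 8 1-{2-methoxy-4,6-bis[(triisopropylsilyl)oxy]phenyl}ethan-1-one
Conditions: TIPSOTf (2.3 equiv), 2,6-lutidine, CH2Cl2, 0 °C → rt
Reagents that add atoms: triisopropylsilyl trifluoromethanesulfonate, CC(C)[Si](OS(=O)(=O)C(F)(F)F)(C(C)C)C(C)C
Why: Silyl ether formation; the silyl triflate is needed for the hydroxyl that is hydrogen-bonded to the acetyl group. Silyl groups are chosen because they have no C–H bond α to oxygen that could compete in step 7 and because they leave at the end with buffered fluoride.

Step 5
Reactants: 8 1-{2-methoxy-4,6-bis[(triisopropylsilyl)oxy]phenyl}ethan-1-one (1.2 equiv); 6 8-bromo-2,2-dimethyl-5-[(triisopropylsilyl)oxy]-2H-chromene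
Product: 9 2-{2,2-dimethyl-5-[(triisopropylsilyl)oxy]-2H-chromen-8-yl}-1-{2-methoxy-4,6-bis[(triisopropylsilyl)oxy]phenyl}ethan-1-one
Conditions: Pd2(dba)3 (2 mol %), XPhos (5 mol %), K3PO4, toluene, 90 °C
Reagents that add atoms: none
Why: Palladium-catalysed α-arylation of a methyl ketone (Buchwald–Hartwig type enolate arylation); the doubly ortho-substituted ketone and the bulky ligand favour monoarylation, and the phosphate base should spare the aryl silyl ethers.

Step 6
Reactants: 9 2-{2,2-dimethyl-5-[(triisopropylsilyl)oxy]-2H-chromen-8-yl}-1-{2-methoxy-4,6-bis[(triisopropylsilyl)oxy]phenyl}ethan-1-one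
Product: 10 2-diazo-2-{2,2-dimethyl-5-[(triisopropylsilyl)oxy]-2H-chromen-8-yl}-1-{2-methoxy-4,6-bis[(triisopropylsilyl)oxy]phenyl}ethan-1-one
Conditions: 4-acetamidobenzenesulfonyl azide (1.5 equiv), DBU (1.5 equiv), MeCN, 0 °C → rt
Reagents that add atoms: 4-acetamidobenzenesulfonyl azide, CC(=O)Nc1ccc(cc1)S(=O)(=O)N=[N+]=[N-]
Why: Regitz diazo transfer to a benzylic ketone; the methylene of 9 is activated by the carbonyl group and by ring B, so DBU should suffice and no auxiliary acyl group is needed.

Step 7
Reactants: 10 2-diazo-2-{2,2-dimethyl-5-[(triisopropylsilyl)oxy]-2H-chromen-8-yl}-1-{2-methoxy-4,6-bis[(triisopropylsilyl)oxy]phenyl}ethan-1-one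
Product: 11 (3S)-3-{2,2-dimethyl-5-[(triisopropylsilyl)oxy]-2H-chromen-8-yl}-5,7-bis[(triisopropylsilyl)oxy]-2,3-dihydro-4H-chromen-4-one
Conditions: Rh2(PTAD)4 [dirhodium tetrakis((1-adamantyl)(phthalimido)acetate)] (1 mol %) as the single enantiomer that delivers (3S)-11, PhCF3, rt → 40 °C, slow addition of 10
Reagents that add atoms: none
Why: Proposed new method: Rh2(PTAD)4 takes N2 from 10 to give a rhodium-bound aryl(acyl)carbene at the future C3, which inserts into a C–H bond of the ring A methoxy group through a concerted, hydride-transfer-like three-centre transition state, so that the C2–C3 and C3–H bonds form in one event. The closest known reaction types are the dirhodium-carboxylate-catalysed cyclization of 2-alkoxyphenyl α-diazo ketones to 2-substituted chroman-4-ones by insertion into the O–CH2R group, and the enantioselective insertion of aryl-substituted donor/acceptor carbenes into methyl C–H bonds of methyl ethers; new is their combination, an aryl(aroyl)carbene inserting into an aryl O–CH3 group to give a 2-unsubstituted 3-arylchromanone. Ring C closes in a six-membered mode (formal 1,6-insertion through the carbene carbon, C4, C4a, C8a, O1 and the methyl carbon), and the C–H bonds attacked are activated by the lone pair on O1, unlike the unactivated methyl C–H bonds of the gem-dimethyl group. C3 is created at the carbene carbon, whose two faces are distinguished only by the chiral phthalimido-carboxylate ligands, since the substrate has no stereocentre. The step needs chemoselectivity for C–H insertion over attack of the carbene on the methoxy oxygen (five-membered oxonium ylide): the donor aryl group tempers the carbene, the aryl ether oxygen is a weak donor, and methyl is a poor group for the 1,2-shift that would drain the ylide, so ylide formation should be reversible and feed back into insertion. The other flanking oxygen is shielded by a bulky silyl group without α-hydrogen, the pyran oxygen could only give a four-membered ylide, and the pyran double bond cannot reach the carbene. The product forms under neutral, aprotic conditions and never meets a base, so C3 should not erode.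

Step 8
Reactants: 11 (3S)-3-{2,2-dimethyl-5-[(triisopropylsilyl)oxy]-2H-chromen-8-yl}-5,7-bis[(triisopropylsilyl)oxy]-2,3-dihydro-4H-chromen-4-one
Product: 12 (3S)-5,7-dihydroxy-3-(5-hydroxy-2,2-dimethyl-2H-chromen-8-yl)-2,3-dihydro-4H-chromen-4-one
Conditions: TBAF (3.5 equiv), AcOH (3.5 equiv), THF, 0 °C
Reagents that add atoms: none
Why: Fluoride-induced cleavage of the three aryl silyl ethers; acetic acid keeps the medium near neutral so that neither phenoxide nor free fluoride can enolize C3, and ring D is not exposed to strong acid.

## Compound list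

1 | 4-bromobenzene-1,3-diol (4-bromoresorcinol) | Oc1ccc(Br)c(O)c1 | starting material
2 | 2-bromo-5-[(triisopropylsilyl)oxy]phenol | Oc1cc(O[Si](C(C)C)(C(C)C)C(C)C)ccc1Br | intermediate
3 | 1-bromo-2-[(2-methylbut-3-yn-2-yl)oxy]-4-[(triisopropylsilyl)oxy]benzene | C#CC(C)(C)Oc1cc(O[Si](C(C)C)(C(C)C)C(C)C)ccc1Br | intermediate
4 | 6-bromo-2-(3-methylbuta-1,2-dien-1-yl)-3-[(triisopropylsilyl)oxy]phenol | CC(C)=C=Cc1c(O)c(Br)ccc1O[Si](C(C)C)(C(C)C)C(C)C | intermediate
5 | 2-bromo-6-(3-methylbut-2-en-1-ylidene)-5-[(triisopropylsilyl)oxy]cyclohexa-2,4-dien-1-one | CC(C)=CC=C1C(=O)C(Br)=CC=C1O[Si](C(C)C)(C(C)C)C(C)C | intermediate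
6 | 8-bromo-2,2-dimethyl-5-[(triisopropylsilyl)oxy]-2H-chromene | CC1(C)C=Cc2c(O[Si](C(C)C)(C(C)C)C(C)C)ccc(Br)c2O1 | intermediate
7 | 1-(2,4-dihydroxy-6-methoxyphenyl)ethan-1-one | CC(=O)c1c(O)cc(O)cc1OC | starting material
8 | 1-{2-methoxy-4,6-bis[(triisopropylsilyl)oxy]phenyl}ethan-1-one | CC(=O)c1c(OC)cc(O[Si](C(C)C)(C(C)C)C(C)C)cc1O[Si](C(C)C)(C(C)C)C(C)C | intermediate
9 | 2-{2,2-dimethyl-5-[(triisopropylsilyl)oxy]-2H-chromen-8-yl}-1-{2-methoxy-4,6-bis[(triisopropylsilyl)oxy]phenyl}ethan-1-one | COc1cc(O[Si](C(C)C)(C(C)C)C(C)C)cc(O[Si](C(C)C)(C(C)C)C(C)C)c1C(=O)Cc1ccc(O[Si](C(C)C)(C(C)C)C(C)C)c2C=CC(C)(C)Oc12 | intermediate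
10 | 2-diazo-2-{2,2-dimethyl-5-[(triisopropylsilyl)oxy]-2H-chromen-8-yl}-1-{2-methoxy-4,6-bis[(triisopropylsilyl)oxy]phenyl}ethan-1-one | COc1cc(O[Si](C(C)C)(C(C)C)C(C)C)cc(O[Si](C(C)C)(C(C)C)C(C)C)c1C(=O)C(=[N+]=[N-])c1ccc(O[Si](C(C)C)(C(C)C)C(C)C)c2C=CC(C)(C)Oc12 | intermediate
11 | (3S)-3-{2,2-dimethyl-5-[(triisopropylsilyl)oxy]-2H-chromen-8-yl}-5,7-bis[(triisopropylsilyl)oxy]-2,3-dihydro-4H-chromen-4-one | CC1(C)C=Cc2c(O[Si](C(C)C)(C(C)C)C(C)C)ccc([C@H]3COc4cc(O[Si](C(C)C)(C(C)C)C(C)C)cc(O[Si](C(C)C)(C(C)C)C(C)C)c4C3=O)c2O1 | intermediate
12 | (3S)-5,7-dihydroxy-3-(5-hydroxy-2,2-dimethyl-2H-chromen-8-yl)-2,3-dihydro-4H-chromen-4-one | CC1(C)C=Cc2c(O)ccc([C@H]3COc4cc(O)cc(O)c4C3=O)c2O1 | target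

## Step count and least certain steps

Total step count: 8. Longest linear sequence: 7 steps (1 → 2 → 3 → 6 → 9 → 10 → 11 → 12); the ring A branch (7 → 8) adds one step.

**Step 7 (key step, bears the label "Proposed new method:").** The most likely failure is diversion of the carbene to a flanking oxygen before it reaches the C–H bond. Attack on the methoxy oxygen followed by 1,2-methyl shift would give a benzofuranone; attack on the neighbouring silyloxy oxygen followed by silyl transfer would give a benzofuran. If insertion does occur, facial discrimination may be weak, because the inserting carbon is an unsubstituted methyl group that gives the catalyst little to hold.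

Fallback, by known chemistry: it sets out from 6 and comes back at 11. Commercial 5,7-dihydroxychroman-4-one is silylated (TIPSOTf, 2,6-lutidine) to 5,7-bis[(triisopropylsilyl)oxy]chroman-4-one F1. Palladium-catalysed α-arylation of F1 with 6 (Pd2(dba)3, XPhos, K3PO4, toluene) gives the racemic isoflavanone F2. Because C3 is labile, F2 is funnelled into one enantiomer by asymmetric transfer hydrogenation under dynamic kinetic resolution (RuCl(p-cymene)[(S,S)-TsDPEN] or its enantiomer, HCO2H/Et3N), which should give the cis-(3S,4S)-isoflavan-4-ol F3 and leave the pyran double bond alone. Oxidation with Dess–Martin periodinane buffered with NaHCO3 returns the ketone 11 without touching C3.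

**Step 5.** The most likely failures are migration of the ortho silyl group from the phenolic oxygen to the enolate oxygen at 90 °C (the phenoxide is the better anion), Heck-type arylation of the pyran double bond, and slow oxidative addition of the electron-rich, ortho-substituted bromide.

Fallback: it sets out from 8 and 6 and comes back at 10, bypassing 9. The lithium enolate of 8, kept at −78 °C (LiN(SiMe3)2, THF), is trifluoroacetylated with 2,2,2-trifluoroethyl trifluoroacetate to the diketone F4. Detrifluoroacetylative diazo transfer (MsN3, Et3N, MeCN, water) then gives the diazomethyl ketone F5. Bromide 6 is converted into the iodide F6 by copper-catalysed aromatic Finkelstein exchange (CuI, NaI, trans-N,N'-dimethylcyclohexane-1,2-diamine, dioxane, 110 °C). Palladium-catalysed C–H arylation of the acyldiazomethane F5 with F6 (Pd(PPh3)4, Ag2CO3, Et3N, toluene, rt) gives 10 without a hot enolate.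

**Step 6.** The most likely failure is slow deprotonation of the hindered, electron-rich benzylic ketone, which leaves time for DBU to attack the aryl silyl ethers and for the sulfonyl azide to decompose.

Fallback: it sets out from 9 and comes back at 10. The activated methylene of 9 is oxidized with SeO2 (dioxane, 80 °C) to the 1,2-diketone F7. Hydrazine condenses at the less hindered carbonyl group next to ring B to give the monohydrazone F8. Dehydrogenation of F8 with MnO2 (CH2Cl2, rt) gives 10.

**Step 2.** The most likely failure is sluggish O-alkylation of the bromine-flanked, weakly nucleophilic phenol by the tertiary propargylic electrophile, with competing elimination of the chloride to the enyne and slow desilylation by DBU.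

Fallback: it sets out from 2 and comes back at 6, bypassing 3 and 4. Phenol 2 is condensed with 3-methylbut-2-enal in the presence of PhB(OH)2 and AcOH (toluene, reflux, water removal). The benzodioxaborinine F9 forms at the only free ortho position, fragments to the same ortho-quinone methide 5, and closes to 6.

## Further compounds

F1 | step 7 | 5,7-bis[(triisopropylsilyl)oxy]-2,3-dihydro-4H-chromen-4-one | O=C1CCOc2cc(O[Si](C(C)C)(C(C)C)C(C)C)cc(O[Si](C(C)C)(C(C)C)C(C)C)c12
F2 | step 7 | racemic 3-{2,2-dimethyl-5-[(triisopropylsilyl)oxy]-2H-chromen-8-yl}-5,7-bis[(triisopropylsilyl)oxy]-2,3-dihydro-4H-chromen-4-one | CC1(C)C=Cc2c(O[Si](C(C)C)(C(C)C)C(C)C)ccc(C3COc4cc(O[Si](C(C)C)(C(C)C)C(C)C)cc(O[Si](C(C)C)(C(C)C)C(C)C)c4C3=O)c2O1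
F3 | step 7 | (3S,4S)-3-{2,2-dimethyl-5-[(triisopropylsilyl)oxy]-2H-chromen-8-yl}-5,7-bis[(triisopropylsilyl)oxy]-3,4-dihydro-2H-chromen-4-ol (cis) | CC1(C)C=Cc2c(O[Si](C(C)C)(C(C)C)C(C)C)ccc([C@H]3COc4cc(O[Si](C(C)C)(C(C)C)C(C)C)cc(O[Si](C(C)C)(C(C)C)C(C)C)c4[C@H]3O)c2O1
F4 | step 5 | 4,4,4-trifluoro-1-{2-methoxy-4,6-bis[(triisopropylsilyl)oxy]phenyl}butane-1,3-dione | COc1cc(O[Si](C(C)C)(C(C)C)C(C)C)cc(O[Si](C(C)C)(C(C)C)C(C)C)c1C(=O)CC(=O)C(F)(F)F
F5 | step 5 | 2-diazo-1-{2-methoxy-4,6-bis[(triisopropylsilyl)oxy]phenyl}ethan-1-one | COc1cc(O[Si](C(C)C)(C(C)C)C(C)C)cc(O[Si](C(C)C)(C(C)C)C(C)C)c1C(=O)C=[N+]=[N-]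
F6 | step 5 | 8-iodo-2,2-dimethyl-5-[(triisopropylsilyl)oxy]-2H-chromene | CC1(C)C=Cc2c(O[Si](C(C)C)(C(C)C)C(C)C)ccc(I)c2O1
F7 | step 6 | 1-{2,2-dimethyl-5-[(triisopropylsilyl)oxy]-2H-chromen-8-yl}-2-{2-methoxy-4,6-bis[(triisopropylsilyl)oxy]phenyl}ethane-1,2-dione | COc1cc(O[Si](C(C)C)(C(C)C)C(C)C)cc(O[Si](C(C)C)(C(C)C)C(C)C)c1C(=O)C(=O)c1ccc(O[Si](C(C)C)(C(C)C)C(C)C)c2C=CC(C)(C)Oc12
F8 | step 6 | 2-{2,2-dimethyl-5-[(triisopropylsilyl)oxy]-2H-chromen-8-yl}-2-hydrazinylidene-1-{2-methoxy-4,6-bis[(triisopropylsilyl)oxy]phenyl}ethan-1-one | COc1cc(O[Si](C(C)C)(C(C)C)C(C)C)cc(O[Si](C(C)C)(C(C)C)C(C)C)c1C(=O)C(=NN)c1ccc(O[Si](C(C)C)(C(C)C)C(C)C)c2C=CC(C)(C)Oc12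
F9 | step 2 | 8-bromo-4-(2-methylprop-1-en-1-yl)-2-phenyl-5-[(triisopropylsilyl)oxy]-4H-1,3,2-benzodioxaborinine | CC(C)=CC1OB(c2ccccc2)Oc2c(Br)ccc(O[Si](C(C)C)(C(C)C)C(C)C)c12
A1 | alternative 1 | 3-iodo-5,7-bis[(triisopropylsilyl)oxy]-4H-chromen-4-one | O=c1c(I)coc2cc(O[Si](C(C)C)(C(C)C)C(C)C)cc(O[Si](C(C)C)(C(C)C)C(C)C)c12
A2 | alternative 1 | 2-{2,2-dimethyl-5-[(triisopropylsilyl)oxy]-2H-chromen-8-yl}-4,4,5,5-tetramethyl-1,3,2-dioxaborolane | CC1(C)C=Cc2c(O[Si](C(C)C)(C(C)C)C(C)C)ccc(B3OC(C)(C)C(C)(C)O3)c2O1
A3 | alternative 1 | 3-{2,2-dimethyl-5-[(triisopropylsilyl)oxy]-2H-chromen-8-yl}-5,7-bis[(triisopropylsilyl)oxy]-4H-chromen-4-one | CC1(C)C=Cc2c(O[Si](C(C)C)(C(C)C)C(C)C)ccc(-c3coc4cc(O[Si](C(C)C)(C(C)C)C(C)C)cc(O[Si](C(C)C)(C(C)C)C(C)C)c4c3=O)c2O1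
A4 | alternative 2 | prop-2-en-1-yl 4-oxo-5,7-bis[(triisopropylsilyl)oxy]-3,4-dihydro-2H-chromene-3-carboxylate | C=CCOC(=O)C1COc2cc(O[Si](C(C)C)(C(C)C)C(C)C)cc(O[Si](C(C)C)(C(C)C)C(C)C)c2C1=O
A5 | alternative 2 | {2,2-dimethyl-5-[(triisopropylsilyl)oxy]-2H-chromen-8-yl}lead triacetate | CC(=O)O[Pb](OC(C)=O)(OC(C)=O)c1ccc(O[Si](C(C)C)(C(C)C)C(C)C)c2C=CC(C)(C)Oc12
A6 | alternative 2 | prop-2-en-1-yl 3-{2,2-dimethyl-5-[(triisopropylsilyl)oxy]-2H-chromen-8-yl}-4-oxo-5,7-bis[(triisopropylsilyl)oxy]-3,4-dihydro-2H-chromene-3-carboxylate (racemic) | C=CCOC(=O)C1(c2ccc(O[Si](C(C)C)(C(C)C)C(C)C)c3C=CC(C)(C)Oc23)COc2cc(O[Si](C(C)C)(C(C)C)C(C)C)cc(O[Si](C(C)C)(C(C)C)C(C)C)c2C1=O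
A7 | alternative 3 | (2E)-3-{2,2-dimethyl-5-[(triisopropylsilyl)oxy]-2H-chromen-8-yl}-1-{2-hydroxy-4,6-bis[(triisopropylsilyl)oxy]phenyl}prop-2-en-1-one | O=C(/C=C/c1ccc(O[Si](C(C)C)(C(C)C)C(C)C)c2C=CC(C)(C)Oc12)c1c(O)cc(O[Si](C(C)C)(C(C)C)C(C)C)cc1O[Si](C(C)C)(C(C)C)C(C)C
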